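**Plan**

- Retrosynthesis: the C11–O acetate bond, the C8–O isobutyrate bond and the two C11–CH3 bonds are cut first, leading back to a bicycle with a C8 ketone and a C7 ester. Then C6–C7 of ring B is cut, then C7–C8 (diazoacetate carbon), C5–C6 (hydroxymethyl unit) and C1–C10 (crotyl unit).
- Enabling feature (guaiane numbering, used for every compound): C6 of the seven-membered ring B is allylic to the C4=C5 double bond of the five-membered ring A enone, and C7 lies between the two oxygen-bearing carbons C8 and C11. C7 can therefore be the carbon of a C8-keto/C11-ester enolate and C6 the free terminus of a C4–C5–C6 allylpalladium unit.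
- Forward: ring A comes from 2-methylcyclopentane-1,3-dione as its vinylogous ester. The C10–C9–C8 chain is joined at C1 by branched crotylation, C6 is added with transposition of the enone, the chain is grown to the β-keto ester, and ring B is closed last at C6–C7.
- Stereochemistry: C10 comes from the chiral iridium catalyst and C1 from the same bond formation. C7 and C8 come from reduction of the cyclic β-keto ester (cis hydroxy ester, hydride anti to the C10 methyl).

Key step: step 10

Assumption: the (Ra,R,R) antipode of the ligand L, O,O′-(1,1′-binaphthalene-2,2′-diyl) N,N-bis(1-phenylethyl)phosphoramidite, is taken to give (S) at C10; if a pilot run shows the opposite sense, the mirror-image ligand is used and nothing else changes.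

**Route**

Step 1
Reactants: 1 2-methylcyclopentane-1,3-dione
Product: 2 3-isobutoxy-2-methylcyclopent-2-en-1-one
Conditions: i-BuOH, TsOH·H2O (cat.), toluene, reflux, Dean–Stark trap
Reagents that add atoms: 2-methylpropan-1-ol, CC(C)CO
Why: Acid-catalysed enol etherification of a cyclic 1,3-diketone (vinylogous ester formation) with azeotropic removal of water is a standard reaction and forms no stereocentre.

Step 2
Reactants: 2 3-isobutoxy-2-methylcyclopent-2-en-1-one; 3 (E)-but-2-enyl methyl carbonate
Product: 6 (5R)-5-[(2S)-but-3-en-2-yl]-3-isobutoxy-2-methylcyclopent-2-en-1-one, via lithium dienolate 4 (not isolated), via copper dienolate 5 (not isolated)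
Conditions: LiN(i-Pr)2 (LDA), THF, −78 °C; CuBr, −78 → −40 °C; then 3, [Ir(cod)Cl]2 (2 mol %), (Ra,R,R)-L (4 mol %, pre-activated with n-PrNH2), THF, −40 → 0 °C
Reagents that add atoms: none
Why: Kinetic deprotonation at C1 and transmetalation to the softer monovalent copper enolate feed an iridium-catalysed branched-selective asymmetric allylic alkylation, a reaction type known for unstabilised ketone and vinylogous-ester enolates, in which the ligand-bound allyl iridium complex is attacked at its methyl-bearing terminus on one face to set C10 as (S), while C1 is set in the same event by the enolate face that turns the ring away from the allyl methyl, any C1 epimer being separable and, as the only base-labile centre, recyclable by equilibration.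

Step 3
Reactants: 6 (5R)-5-[(2S)-but-3-en-2-yl]-3-isobutoxy-2-methylcyclopent-2-en-1-one
Product: 7 (5R)-5-[(2S)-4-hydroxybutan-2-yl]-3-isobutoxy-2-methylcyclopent-2-en-1-one
Conditions: 9-BBN, THF, 0 °C → rt; then aq. NaOAc, 30% H2O2, 0 °C → rt
Reagents that add atoms: hydrogen peroxide, OO
Why: Anti-Markovnikov hydroboration–oxidation of the terminal vinyl group with bulky 9-BBN is chemoselective over the deactivated vinylogous ester carbonyl and its tetrasubstituted double bond, and the buffered oxidation leaves C1 untouched.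

Step 4
Reactants: 7 (5R)-5-[(2S)-4-hydroxybutan-2-yl]-3-isobutoxy-2-methylcyclopent-2-en-1-one
Product: 8 (5R)-5-[(2S)-4-(tert-butyldiphenylsilyloxy)butan-2-yl]-3-isobutoxy-2-methylcyclopent-2-en-1-one
Conditions: TBDPSCl, imidazole, DMF, rt
Reagents that add atoms: tert-butyl(chloro)diphenylsilane, CC(C)(C)[Si](Cl)(c1ccccc1)c1ccccc1
Why: Silyl ether formation masks the primary alcohol with a group that should survive the organomagnesium, peroxide and dilute-acid operations of the next step.

Step 5
Reactants: 8 (5R)-5-[(2S)-4-(tert-butyldiphenylsilyloxy)butan-2-yl]-3-isobutoxy-2-methylcyclopent-2-en-1-one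
Product: 11 (4R)-4-[(2S)-4-(tert-butyldiphenylsilyloxy)butan-2-yl]-3-(hydroxymethyl)-2-methylcyclopent-2-en-1-one, via chloromagnesium carbinolate 9 (not isolated), via tertiary allylic diol 10 (not isolated)
Conditions: (i-PrO)Me2SiCH2MgCl, THF, 0 °C → rt; then KF, KHCO3, 30% H2O2, THF–MeOH, rt; then Na2S2O3, 1 M HCl, THF, 0 °C
Reagents that add atoms: (isopropoxydimethylsilyl)methylmagnesium chloride, CC(C)O[Si](C)(C)C[Mg]Cl; hydrogen peroxide, OO; water, O
Why: This is a Stork–Danheiser transposition with a hydroxymethyl anion equivalent, in which the silylmethyl Grignard reagent adds 1,2 to the C5 carbonyl, Tamao oxidation of the C–Si bond is done while the ring is still an enol ether (so no γ-silyl enone meets peroxide), and dilute acid then hydrolyses the enol ether and eliminates the tertiary hydroxyl to leave the ketone at C3 and the hydroxymethyl group on C5.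

Step 6
Reactants: 11 (4R)-4-[(2S)-4-(tert-butyldiphenylsilyloxy)butan-2-yl]-3-(hydroxymethyl)-2-methylcyclopent-2-en-1-one
Product: 12 ethyl [(5R)-5-[(2S)-4-(tert-butyldiphenylsilyloxy)butan-2-yl]-2-methyl-3-oxocyclopent-1-en-1-yl]methyl carbonate
Conditions: ClCO2Et, pyridine, CH2Cl2, 0 °C
Reagents that add atoms: ethyl chloroformate, CCOC(=O)Cl
Why: Acylation of the primary allylic alcohol gives the allylic ethyl carbonate, a leaving group that ionises under neutral conditions and releases the same alkoxide as the ester later carried by the nucleophile.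

Step 7
Reactants: 12 ethyl [(5R)-5-[(2S)-4-(tert-butyldiphenylsilyloxy)butan-2-yl]-2-methyl-3-oxocyclopent-1-en-1-yl]methyl carbonate
Product: 13 ethyl [(5R)-5-[(2S)-4-hydroxybutan-2-yl]-2-methyl-3-oxocyclopent-1-en-1-yl]methyl carbonate
Conditions: HF·pyridine, THF–pyridine, 0 °C → rt
Reagents that add atoms: none
Why: Fluoride desilylation under mildly acidic conditions removes the silyl ether while sparing the carbonate and the enone, which are sensitive to base and not to acid.

Step 8
Reactants: 13 ethyl [(5R)-5-[(2S)-4-hydroxybutan-2-yl]-2-methyl-3-oxocyclopent-1-en-1-yl]methyl carbonate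
Product: 14 ethyl [(5R)-2-methyl-3-oxo-5-[(2S)-4-oxobutan-2-yl]cyclopent-1-en-1-yl]methyl carbonate
Conditions: Dess–Martin periodinane, NaHCO3, CH2Cl2, 0 °C → rt
Reagents that add atoms: none
Why: Dess–Martin oxidation of a primary alcohol stops at the aldehyde under buffered, non-basic conditions that should leave the carbonate, the enone and the C1 and C10 centres unchanged.

Step 9
Reactants: 14 ethyl [(5R)-2-methyl-3-oxo-5-[(2S)-4-oxobutan-2-yl]cyclopent-1-en-1-yl]methyl carbonate; 15 ethyl diazoacetate
Product: 16 ethyl (5S)-5-[(1R)-2-{[(ethoxycarbonyl)oxy]methyl}-3-methyl-4-oxocyclopent-2-en-1-yl]-3-oxohexanoate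
Conditions: SnCl2 (10 mol %), CH2Cl2, rt
Reagents that add atoms: none
Why: In the Roskamp homologation the Lewis acid promotes addition of the diazo ester to the aldehyde and a 1,2-hydride shift with loss of N2 gives the β-keto ester directly, the reaction being selective for the aldehyde over the ring ketone.

Step 10
Reactants: 16 ethyl (5S)-5-[(1R)-2-{[(ethoxycarbonyl)oxy]methyl}-3-methyl-4-oxocyclopent-2-en-1-yl]-3-oxohexanoate
Product: 17 ethyl (5S,8S,8aR)-3,8-dimethyl-2,6-dioxo-1,2,4,5,6,7,8,8a-octahydroazulene-5-carboxylate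
Conditions: Pd(PPh3)4 (10 mol %), THF, 0.005 M, slow addition of 16, 60 °C
Reagents that add atoms: none
Why: Zerovalent palladium ionises the C6 ethyl carbonate with loss of CO2 to a C4–C5–C6 π-allyl complex, and the ethoxide set free deprotonates the β-keto ester, so no external base is present. The soft C7 enolate then attacks the unsubstituted C6 terminus on the face opposite palladium, which is the intramolecular Tsuji–Trost allylic alkylation of a stabilised carbon nucleophile, known for closures of five- to seven-membered and larger rings. Ring B closes in a 7-exo mode through C1, the substituent on the central allyl carbon, with the departing metal outside the new ring, and the C4=C5 double bond returns into conjugation with the C3 ketone. C7 is the one new stereocentre; it lies between two carbonyl groups, equilibrates through the enol and is fixed only in step 11, while C1 and C10 pass unchanged under the neutral conditions. The step needs attack at C6 and not at C4: C4 is fully substituted and carries the acyl group, and its alkylation would give a bridged ring with a quaternary carbon and an unconjugated methylene. Conjugate addition of the enolate to C5 is held back because the enolate arises mainly in molecules whose enone has already become the allyl complex, and high dilution suppresses dimerisation.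

Step 11
Reactants: 17 ethyl (5S,8S,8aR)-3,8-dimethyl-2,6-dioxo-1,2,4,5,6,7,8,8a-octahydroazulene-5-carboxylate
Product: 18 ethyl (5S,6R,8S,8aR)-2,6-dihydroxy-3,8-dimethyl-1,2,4,5,6,7,8,8a-octahydroazulene-5-carboxylate (both C3 carbinol epimers)
Conditions: NaBH4, CeCl3·7H2O, EtOH, −40 → 0 °C
Reagents that add atoms: none
Why: Luche reduction takes both ketones 1,2, and at C8 the keto ester epimers interconvert through the enol while hydride should add to the ring face opposite the C7 ester and the C10 methyl, which lie on the same face in the 7S epimer, to give the cis 8R hydroxy ester, the C3 carbinol forming as an inconsequential mixture.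

Step 12
Reactants: 18 ethyl (5S,6R,8S,8aR)-2,6-dihydroxy-3,8-dimethyl-1,2,4,5,6,7,8,8a-octahydroazulene-5-carboxylate
Product: 19 (5S,6R,8S,8aR)-5-(2-hydroxypropan-2-yl)-3,8-dimethyl-1,2,4,5,6,7,8,8a-octahydroazulene-2,6-diol (both C3 carbinol epimers)
Conditions: MeMgBr (8 equiv), THF, −20 °C → rt
Reagents that add atoms: methylmagnesium bromide, C[Mg]Br
Why: Double Grignard addition to the ester builds the C11 dimethylcarbinol while the C3 and C8 hydroxyls are masked in the flask as magnesium alkoxides, and addition should outrun enolisation at C7 at this temperature.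

Step 13
Reactants: 19 (5S,6R,8S,8aR)-5-(2-hydroxypropan-2-yl)-3,8-dimethyl-1,2,4,5,6,7,8,8a-octahydroazulene-2,6-diol
Product: 20 (5S,6R,8S,8aR)-6-hydroxy-5-(2-hydroxypropan-2-yl)-3,8-dimethyl-4,5,6,7,8,8a-hexahydroazulen-2(1H)-one
Conditions: MnO2 (excess), CH2Cl2, rt
Reagents that add atoms: none
Why: Chemoselective allylic oxidation with MnO2 returns only the C3 alcohol to the conjugated ketone, merges the C3 epimers and leaves the saturated secondary C8 and tertiary C11 hydroxyls alone.

Step 14
Reactants: 20 (5S,6R,8S,8aR)-6-hydroxy-5-(2-hydroxypropan-2-yl)-3,8-dimethyl-4,5,6,7,8,8a-hexahydroazulen-2(1H)-one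
Product: 21 (5S,6R,8S,8aR)-5-(2-hydroxypropan-2-yl)-3,8-dimethyl-2-oxo-1,2,4,5,6,7,8,8a-octahydroazulen-6-yl 2-methylpropanoate
Conditions: (i-PrCO)2O, DMAP (cat.), pyridine, CH2Cl2, 0 °C → rt
Reagents that add atoms: 2-methylpropanoic anhydride, CC(C)C(=O)OC(=O)C(C)C
Why: DMAP-catalysed acylation esterifies the secondary C8 hydroxyl selectively because the tertiary C11 hydroxyl is too hindered to react under these conditions.

Step 15
Reactants: 21 (5S,6R,8S,8aR)-5-(2-hydroxypropan-2-yl)-3,8-dimethyl-2-oxo-1,2,4,5,6,7,8,8a-octahydroazulen-6-yl 2-methylpropanoate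
Product: 22 (5S,6R,8S,8aR)-5-(2-acetoxypropan-2-yl)-3,8-dimethyl-2-oxo-1,2,4,5,6,7,8,8a-octahydroazulen-6-yl 2-methylpropanoate (CNP0197994.1)
Conditions: Ac2O, Sc(OTf)3 (5 mol %), MeCN, −20 °C
Reagents that add atoms: acetic anhydride, CC(=O)OC(C)=O
Why: Lewis-acid-catalysed acylation with Sc(OTf)3 and the anhydride at low temperature is a known way to esterify hindered tertiary alcohols without elimination, and the enone and the isobutyrate should be inert to it.

**Compound list**

1 | 2-methylcyclopentane-1,3-dione | CC1C(=O)CCC1=O | starting material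
2 | 3-isobutoxy-2-methylcyclopent-2-en-1-one | CC(C)COC1=C(C)C(=O)CC1 | intermediate
3 | (E)-but-2-enyl methyl carbonate | C/C=C/COC(=O)OC | starting material
4 | lithium 4-isobutoxy-5-methylcyclopenta-1,4-dien-1-olate (lithium dienolate of 2) | CC1=C(OCC(C)C)CC=C1[O-].[Li+] | intermediate
5 | copper 4-isobutoxy-5-methylcyclopenta-1,4-dien-1-olate (monovalent copper dienolate of 2) | CC1=C(OCC(C)C)CC=C1O[Cu] | intermediate
6 | (5R)-5-[(2S)-but-3-en-2-yl]-3-isobutoxy-2-methylcyclopent-2-en-1-one | C=C[C@H](C)[C@H]1CC(OCC(C)C)=C(C)C1=O | intermediate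
7 | (5R)-5-[(2S)-4-hydroxybutan-2-yl]-3-isobutoxy-2-methylcyclopent-2-en-1-one | OCC[C@H](C)[C@H]1CC(OCC(C)C)=C(C)C1=O | intermediate
8 | (5R)-5-[(2S)-4-(tert-butyldiphenylsilyloxy)butan-2-yl]-3-isobutoxy-2-methylcyclopent-2-en-1-one | CC(C)(C)[Si](OCC[C@H](C)[C@H]1CC(OCC(C)C)=C(C)C1=O)(c1ccccc1)c1ccccc1 | intermediate
9 | chloromagnesium (5R)-5-[(2S)-4-(tert-butyldiphenylsilyloxy)butan-2-yl]-3-isobutoxy-1-[(isopropoxydimethylsilyl)methyl]-2-methylcyclopent-2-en-1-olate (both carbinol epimers) | CC(C)(C)[Si](OCC[C@H](C)[C@H]1CC(OCC(C)C)=C(C)C1(O[Mg]Cl)C[Si](C)(C)OC(C)C)(c1ccccc1)c1ccccc1 | intermediate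
10 | (5R)-5-[(2S)-4-(tert-butyldiphenylsilyloxy)butan-2-yl]-1-(hydroxymethyl)-3-isobutoxy-2-methylcyclopent-2-en-1-ol (both carbinol epimers) | CC(C)(C)[Si](OCC[C@H](C)[C@H]1CC(OCC(C)C)=C(C)C1(O)CO)(c1ccccc1)c1ccccc1 | intermediate
11 | (4R)-4-[(2S)-4-(tert-butyldiphenylsilyloxy)butan-2-yl]-3-(hydroxymethyl)-2-methylcyclopent-2-en-1-one | CC(C)(C)[Si](OCC[C@H](C)[C@H]1CC(=O)C(C)=C1CO)(c1ccccc1)c1ccccc1 | intermediate
12 | ethyl [(5R)-5-[(2S)-4-(tert-butyldiphenylsilyloxy)butan-2-yl]-2-methyl-3-oxocyclopent-1-en-1-yl]methyl carbonate | CC(C)(C)[Si](OCC[C@H](C)[C@H]1CC(=O)C(C)=C1COC(=O)OCC)(c1ccccc1)c1ccccc1 | intermediate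
13 | ethyl [(5R)-5-[(2S)-4-hydroxybutan-2-yl]-2-methyl-3-oxocyclopent-1-en-1-yl]methyl carbonate | OCC[C@H](C)[C@H]1CC(=O)C(C)=C1COC(=O)OCC | intermediate
14 | ethyl [(5R)-2-methyl-3-oxo-5-[(2S)-4-oxobutan-2-yl]cyclopent-1-en-1-yl]methyl carbonate | O=CC[C@H](C)[C@H]1CC(=O)C(C)=C1COC(=O)OCC | intermediate
15 | ethyl diazoacetate | CCOC(=O)C=[N+]=[N-] | starting material
16 | ethyl (5S)-5-[(1R)-2-{[(ethoxycarbonyl)oxy]methyl}-3-methyl-4-oxocyclopent-2-en-1-yl]-3-oxohexanoate | CCOC(=O)CC(=O)C[C@H](C)[C@H]1CC(=O)C(C)=C1COC(=O)OCC | intermediate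
17 | ethyl (5S,8S,8aR)-3,8-dimethyl-2,6-dioxo-1,2,4,5,6,7,8,8a-octahydroazulene-5-carboxylate (C7 labile, drawn as the 7S keto form) | CCOC(=O)[C@H]1CC2=C(C)C(=O)C[C@@H]2[C@@H](C)CC1=O | intermediate
18 | ethyl (5S,6R,8S,8aR)-2,6-dihydroxy-3,8-dimethyl-1,2,4,5,6,7,8,8a-octahydroazulene-5-carboxylate (both C3 carbinol epimers) | CCOC(=O)[C@H]1CC2=C(C)C(O)C[C@@H]2[C@@H](C)C[C@H]1O | intermediate
19 | (5S,6R,8S,8aR)-5-(2-hydroxypropan-2-yl)-3,8-dimethyl-1,2,4,5,6,7,8,8a-octahydroazulene-2,6-diol (both C3 carbinol epimers) | CC(C)(O)[C@H]1CC2=C(C)C(O)C[C@@H]2[C@@H](C)C[C@H]1O | intermediate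
20 | (5S,6R,8S,8aR)-6-hydroxy-5-(2-hydroxypropan-2-yl)-3,8-dimethyl-4,5,6,7,8,8a-hexahydroazulen-2(1H)-one | CC(C)(O)[C@H]1CC2=C(C)C(=O)C[C@@H]2[C@@H](C)C[C@H]1O | intermediate
21 | (5S,6R,8S,8aR)-5-(2-hydroxypropan-2-yl)-3,8-dimethyl-2-oxo-1,2,4,5,6,7,8,8a-octahydroazulen-6-yl 2-methylpropanoate | CC(C)(O)[C@H]1CC2=C(C)C(=O)C[C@@H]2[C@@H](C)C[C@H]1OC(=O)C(C)C | intermediate
22 | (5S,6R,8S,8aR)-5-(2-acetoxypropan-2-yl)-3,8-dimethyl-2-oxo-1,2,4,5,6,7,8,8a-octahydroazulen-6-yl 2-methylpropanoate | CC(=O)OC(C)(C)[C@H]1CC2=C(C)C(=O)C[C@@H]2[C@@H](C)C[C@H]1OC(=O)C(C)C | target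

**Count and risks**

Total step count: 15. Longest linear sequence: 15 steps (from compound 1; compounds 3 and 15 are bought).

Steps most likely to fail:

1. Step 2. The enolate may attack the unsubstituted allyl terminus (linear crotyl product), select the faces of the small methyl-substituted allyl poorly, scramble by proton transfer before it is intercepted, or fail to discriminate its own two faces (C1 epimers). The fallback sets out from compound 2 and comes back at compound 6. Commercial (S)-but-3-en-2-ol is converted with methyl chloroformate and pyridine into (S)-but-3-en-2-yl methyl carbonate F1. Copper dienolate 5, made from 2 as in step 2, is then alkylated with F1 under RhCl(PPh3)3 modified with P(OMe)3 in THF at −10 °C. This rhodium-catalysed allylic alkylation of copper enolates is regiospecific for the carbon that carried the leaving group and runs with net retention, so C10 is taken from the enantiopure carbonate and not from a catalyst, and the low temperature limits proton transfer. It does not improve control at C1, so C1 epimers are separated and the unwanted one re-equilibrated with base, as in the main step.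

2. Step 10. Ionisation of an allylic carbonate conjugated to a ketone may be slow and the seven-membered closure slower still, which would let the enolate add to the enone at C5 (six-membered ring) or alkylate a second molecule. The fallback sets out from compound 12 and comes back at compound 18; it closes the same C6–C7 bond with ring A at the alcohol oxidation level. NaBH4 and CeCl3·7H2O in EtOH reduce the ring ketone of 12 to ethyl [(5R)-5-[(2S)-4-(tert-butyldiphenylsilyloxy)butan-2-yl]-3-hydroxy-2-methylcyclopent-1-en-1-yl]methyl carbonate F2 (both C3 epimers). HF·pyridine gives ethyl [(5R)-3-hydroxy-5-[(2S)-4-hydroxybutan-2-yl]-2-methylcyclopent-1-en-1-yl]methyl carbonate F3. TEMPO with PhI(OAc)2 oxidises only the primary alcohol to ethyl [(5R)-3-hydroxy-2-methyl-5-[(2S)-4-oxobutan-2-yl]cyclopent-1-en-1-yl]methyl carbonate F4. Compound 15 with SnCl2 then gives ethyl (5S)-5-[(1R)-2-{[(ethoxycarbonyl)oxy]methyl}-4-hydroxy-3-methylcyclopent-2-en-1-yl]-3-oxohexanoate F5. Pd(PPh3)4 closes ring B on an allyl unit that is no longer electron-poor and in a molecule that has no Michael acceptor, giving ethyl (5S,8S,8aR)-2-hydroxy-3,8-dimethyl-6-oxo-1,2,4,5,6,7,8,8a-octahydroazulene-5-carboxylate F6. NaBH4 in EtOH reduces its C8 ketone to give compound 18.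

3. Step 11. Hydride may be delivered to the wrong face of C8, or through the wrong C7 epimer, giving the trans hydroxy ester or the cis isomer of opposite sense. The fallback sets out from compound 17 and comes back at compound 18; it replaces substrate control by catalyst control. Asymmetric transfer hydrogenation with dynamic kinetic resolution, using RuCl(p-cymene)[(R,R)-TsDPEN] (or its mirror image, whichever matches 8R in a pilot run) and HCO2H–Et3N, is known to give cis hydroxy esters from cyclic β-keto esters and should leave the tetrasubstituted enone alone. It gives ethyl (5S,6R,8S,8aR)-6-hydroxy-3,8-dimethyl-2-oxo-1,2,4,5,6,7,8,8a-octahydroazulene-5-carboxylate F7, whose ring ketone is then reduced with NaBH4 and CeCl3·7H2O in EtOH to compound 18.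

**Further compounds**

F1 | step 2 | (S)-but-3-en-2-yl methyl carbonate | C=C[C@H](C)OC(=O)OC
F2 | step 10 | ethyl [(5R)-5-[(2S)-4-(tert-butyldiphenylsilyloxy)butan-2-yl]-3-hydroxy-2-methylcyclopent-1-en-1-yl]methyl carbonate (both C3 epimers) | CC(C)(C)[Si](OCC[C@H](C)[C@H]1CC(O)C(C)=C1COC(=O)OCC)(c1ccccc1)c1ccccc1
F3 | step 10 | ethyl [(5R)-3-hydroxy-5-[(2S)-4-hydroxybutan-2-yl]-2-methylcyclopent-1-en-1-yl]methyl carbonate (both C3 epimers) | OCC[C@H](C)[C@H]1CC(O)C(C)=C1COC(=O)OCC
F4 | step 10 | ethyl [(5R)-3-hydroxy-2-methyl-5-[(2S)-4-oxobutan-2-yl]cyclopent-1-en-1-yl]methyl carbonate (both C3 epimers) | O=CC[C@H](C)[C@H]1CC(O)C(C)=C1COC(=O)OCC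
F5 | step 10 | ethyl (5S)-5-[(1R)-2-{[(ethoxycarbonyl)oxy]methyl}-4-hydroxy-3-methylcyclopent-2-en-1-yl]-3-oxohexanoate (both C3 epimers) | CCOC(=O)CC(=O)C[C@H](C)[C@H]1CC(O)C(C)=C1COC(=O)OCC
F6 | step 10 | ethyl (5S,8S,8aR)-2-hydroxy-3,8-dimethyl-6-oxo-1,2,4,5,6,7,8,8a-octahydroazulene-5-carboxylate (both C3 epimers) | CCOC(=O)[C@H]1CC2=C(C)C(O)C[C@@H]2[C@@H](C)CC1=O
F7 | step 11 | ethyl (5S,6R,8S,8aR)-6-hydroxy-3,8-dimethyl-2-oxo-1,2,4,5,6,7,8,8a-octahydroazulene-5-carboxylate | CCOC(=O)[C@H]1CC2=C(C)C(=O)C[C@@H]2[C@@H](C)C[C@H]1O
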